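(The runs come from a simulation for substances that don't exist, noise included.)

The constants of the proposed steps are hidden from us, so we read one number that stands for their contest: free catalyst takes each substrate into its own intermediate, and reagent turns that intermediate into product and frees the catalyst again.

| setting | spring | noon | dawn | flask |
|---|---|---|---|---|
| left-handed substrate | 16 mM | 62 mM | 31 mM | 31 mM |
| right-handed substrate | 16 mM | 62 mM | 31 mM | 31 mM |
| reagent | 18.6 mM | 18.6 mM | 9.3 mM | 18.6 mM |
| free catalyst | 2 mM | 2 mM | 2 mM | 2.0 mM |
| impurity | 0.93 mM | 0.93 mM | 0.93 mM | 0.93 mM |
| added ligand | 2.6 mM | 2.6 mM | 2.6 mM | 2.6 mM |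
| remark | run made earlier | run made earlier | run made earlier |  |
| time |  |  |  | 3.0 h |

- spring (time / min: left-handed product / %, right-handed product / %): 8.00: 0.9, 0.5; 20.0: 0.9, 0.4; 40.0: 2.6, 0.6; 60.0: 3.5, 0.8; 80.0: 4.2, 0.9; 120: 4.7, 1.4
- noon (time / min: left-handed product / %, right-handed product / %): 8.00: 0, 0; 15.0: 0.2, 0; 25.0: 0.1, 1.2; 40.0: 0.9, 1.0; 60.0: 1.7, 0.1; 120: 3.3, 1.9
- dawn (time / min: left-handed product / %, right-handed product / %): 8.00: 0.3, 0.5; 15.0: 0.7, 0.6; 30.0: 0.5, 0.5; 60.0: 1.2, 0.4; 120: 1.9, 0.7

(each reading ± 0.5 percentage points)

- free catalyst is single-handed; left-handed substrate and right-handed substrate are mirror images of each other, charged as a racemate, each of them at the stated concentration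
- the numbers in the tables scatter with a standard deviation of 0.5 percentage points
- steps that have been proposed: free catalyst -> spent catalyst B; reagent + catalyst intermediate A -> free catalyst + left-handed product; free catalyst + left-handed substrate <-> catalyst intermediate A; reagent + catalyst intermediate B -> free catalyst + right-handed product; free catalyst + impurity -> spent catalyst A; free catalyst + added ligand <-> idle complex; free catalyst + right-handed substrate <-> catalyst intermediate B
- an excess is the difference of the two amounts in percent of their sum
- an excess is below zero if the other one leads

- excess of left-handed product over right-handed product in the product at 10 min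
- excess of left-handed product over right-handed product in the product at 3.0 h
- part of the left-handed substrate and right-handed substrate charged together that has reacted at 3.0 h

We work with the fraction left. Let f be the fraction of a substrate's own charge not yet turned into product, and let the selectivity factor s be ln f of the left-handed substrate over ln f of the right-handed substrate. While little has reacted, the excess in the product is s minus one over s plus one.

Take the substrate charge first. By hand, it should fill both intermediates and leave s alone. The mean of the last two readings gives 4.01 in spring and 2.54 in noon, but the right-handed readings behind the noon value are 0.1% and 1.9%, each scattering by 0.5 percentage points, so these two values show no fall with charge. The geometric mean of those two charges is 31.5 mM, next to the 31 mM of the flask, so we take 3.19, the selectivity factor expected of the flask.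

Next, the reagent. By hand, it should speed both branches alike. Dawn, with 9.3 mM, gives 2.85, and with right-handed readings of 0.7% scattering by 0.5 points, that is no visible change.

Added ligand holds free catalyst away from both branches, so by hand it slows both and leaves s; the earlier runs hold it at 2.6 mM.

So we expect an excess near 52.3% at both asked times in the flask. The late right-handed readings are the ones to watch. For the amount reacted, the same two runs give 5.72% at 120 min, so we expect somewhat more at 3.0 h.

The forecast differs from us on the early excess, saying 10% at 10 min, 50% at 3.0 h and 6.6% reacted, on the ground that “Catalyst probably enters intermediate B quickly, then drains towards A, so the excess grows with time”.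

The flask gives 50.1%, 58.4% and 6.57%.

    free catalyst → spent catalyst B (k = 0.0140 min⁻¹)
    reagent + catalyst intermediate A → free catalyst + left-handed product (k = 3.99 M⁻¹ min⁻¹)
    free catalyst + left-handed substrate ⇌ catalyst intermediate A (K = 72.0 M⁻¹, k = 16.7 M⁻¹ min⁻¹)
    reagent + catalyst intermediate B → free catalyst + right-handed product (k = 0.924 M⁻¹ min⁻¹)
    free catalyst + impurity → spent catalyst A (k = 975 M⁻¹ min⁻¹)
    free catalyst + added ligand ⇌ idle complex (K = 680 M⁻¹, k = 14.1 M⁻¹ min⁻¹)
    free catalyst + right-handed substrate ⇌ catalyst intermediate B (K = 60.7 M⁻¹, k = 205 M⁻¹ min⁻¹)

At 3.0 h the flask holds 4.72% of left-handed product and 1.24% of right-handed product, so its s is 3.95, higher than our 3.19. A neighbouring flask with 74 mM of reagent, its other charges as in the recipe, holds 12.0% of left-handed product and 5.41% of right-handed product at that time. The same reckoning gives it an s of 2.40, lower than the flask's. In that neighbouring flask, 17.9% has reacted, and its excess at 3.0 h stands at 37.9%.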